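**Retrosynthetic overview**

1. Target ⇐ cross-metathesis (side-chain terminus), Mitsunobu acetate with inversion (C7), Felkin–Anh allylation of a C3 acetyl group ⇐ bicyclic α-methylene ketone 16.
2. 16 ⇐ ester→methylidene and enol ether→ketone adjustment, plus a face-selective hydrogenation (sets C3a) ⇐ cyclohepta-1,4-diene 13, made by a catalytic formal [4+3] cycloaddition (cyclopropanation/Cope) of vinylcyclopentene 8 with 2-siloxyvinyl diazoacetate 11.
3. Enabling feature: in the seven-membered ring, C8(H2)–C7(O)–C6(=CH2) is the C3 unit of a 2-siloxyvinyl carbenoid (oxygen on the central carbon, the carbenoid ester carbon becoming the exocyclic methylene). The other four ring carbons C5–C4–C3a–C8a, with the methyl on C8a and C3a/C8a shared with the cyclopentane, are a 2-methyl-1-vinylcyclopentene diene.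
4. 8 ⇐ (S)-limonene: the cyclohexene is cleaved and re-closed to the cyclopentene (ozonolysis/aldol condensation); its stereocentre becomes C3 and its isopropenyl group the masked acetyl group.
5. Ring order: cyclopentane first (step 4), cycloheptane last (step 8). C3 is bought, C8a is set by the catalyst, and C3a, C7 and the side-chain carbinol carbon are relayed by substrate control.

Key step: step 8

Remark: bicyclic compounds carry the hydroazulene numbering of the target (C3 side-chain carbon, C3a ring-fusion CH, C6 methylidene carbon, C7 oxygenated carbon, C8a methyl-bearing carbon); the catalyst antipode in step 8 is named on the assumption that Rh2(PTAD)4 shows the usual sense of induction of S/R-configured Rh(II) carboxylates with terminal olefins.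

**Route**

Step 1
Reactants: 1 (S)-(−)-limonene
Product: 3 1-[(1S)-4-methylcyclohex-3-en-1-yl]ethan-1-one, via limonene-8,9-diol 2 (not isolated)
Conditions: K2OsO2(OH)4 (0.5 mol %), (DHQD)2PHAL (1 mol %), NMO, acetone/H2O, 0 °C; silica plug; then NaIO4, THF/H2O, rt
Reagents that add atoms: N-methylmorpholine N-oxide, C[N+]1([O-])CCOCC1; water, O
Why: Ligand-accelerated catalytic osmium dihydroxylation (used here only for site selectivity) should pick the unhindered exocyclic 1,1-disubstituted olefin over the cyclic trisubstituted one, and periodate glycol cleavage (Malaprade) then leaves the methyl ketone without touching the stereocentre.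

Step 2
Reactants: 3 1-[(1S)-4-methylcyclohex-3-en-1-yl]ethan-1-one
Product: 4 2-methyl-2-[(1S)-4-methylcyclohex-3-en-1-yl]-1,3-dioxolane
Conditions: TMSOCH2CH2OTMS, TMSOTf (3 mol %), CH2Cl2, −78 → −20 °C
Reagents that add atoms: 1,2-bis(trimethylsilyloxy)ethane, C[Si](C)(C)OCCO[Si](C)(C)C
Why: Low-temperature TMSOTf-catalysed ketalisation with the bis-silyl ether is non-enolising, so the α-stereocentre should be kept while the acetyl group is masked for all later steps.

Step 3
Reactants: 4 2-methyl-2-[(1S)-4-methylcyclohex-3-en-1-yl]-1,3-dioxolane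
Product: 6 (3S)-3-(2-methyl-1,3-dioxolan-2-yl)-6-oxoheptanal, via ozonide 5 (not isolated)
Conditions: O3, CH2Cl2, −78 °C; then PPh3, −78 °C → rt
Reagents that add atoms: ozone, [O-][O+]=O
Why: Ozonolysis with reductive work-up cleaves the only C=C bond to the 1,6-keto aldehyde, and the stereocentre (β to the aldehyde) is not epimerisable.

Step 4
Reactants: 6 (3S)-3-(2-methyl-1,3-dioxolan-2-yl)-6-oxoheptanal
Product: 7 (5S)-2-methyl-5-(2-methyl-1,3-dioxolan-2-yl)cyclopent-1-ene-1-carbaldehyde
Conditions: piperidine (0.3 equiv), AcOH (0.3 equiv), 4 Å MS, toluene, 60 °C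
Reagents that add atoms: none
Why: Amine-catalysed intramolecular aldol condensation, in which the aldehyde enamine (formed faster than the ketone enamine) adds 5-exo to the methyl ketone and dehydration gives the tetrasubstituted enal; no stereocentre is formed and the resident one is not acidic.

Step 5
Reactants: 7 (5S)-2-methyl-5-(2-methyl-1,3-dioxolan-2-yl)cyclopent-1-ene-1-carbaldehyde
Product: 8 2-[(1S)-2-ethenyl-3-methylcyclopent-2-en-1-yl]-2-methyl-1,3-dioxolane
Conditions: Ph3PCH3Br, KOt-Bu, THF, 0 °C → rt
Reagents that add atoms: methyltriphenylphosphonium bromide, C[P+](c1ccccc1)(c1ccccc1)c1ccccc1.[Br-]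
Why: Wittig methylenation of the aldehyde should give the 1-vinylcyclopentene diene without forming or disturbing a stereocentre.

Step 6
Reactants: 9 methyl acetoacetate
Product: 10 methyl 2-diazo-3-oxobutanoate
Conditions: p-ABSA, Et3N, MeCN, 0 °C → rt
Reagents that add atoms: 4-acetamidobenzenesulfonyl azide, CC(=O)Nc1ccc(cc1)S(=O)(=O)N=[N+]=[N-]
Why: Regitz diazo transfer to the active methylene group; no stereocentre.

Step 7
Reactants: 10 methyl 2-diazo-3-oxobutanoate
Product: 11 methyl 3-[(tert-butyldimethylsilyl)oxy]-2-diazobut-3-enoate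
Conditions: TBSOTf, Et3N, CH2Cl2, 0 °C
Reagents that add atoms: tert-butyldimethylsilyl trifluoromethanesulfonate, CC(C)(C)[Si](C)(C)OS(=O)(=O)C(F)(F)F
Why: O-Silylation of the ketone enolate (silyl enol ether formation) gives the 2-siloxyvinyl diazoacetate, a donor/acceptor carbene precursor; no stereocentre.

Step 8
Reactants: 8 2-[(1S)-2-ethenyl-3-methylcyclopent-2-en-1-yl]-2-methyl-1,3-dioxolane; 11 methyl 3-[(tert-butyldimethylsilyl)oxy]-2-diazobut-3-enoate
Product: 13 methyl (3S,8aR)-7-[(tert-butyldimethylsilyl)oxy]-8a-methyl-3-(2-methyl-1,3-dioxolan-2-yl)-1,2,3,5,8,8a-hexahydroazulene-6-carboxylate, via cis-divinylcyclopropane 12 (not isolated)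
Conditions: Rh2(S-PTAD)4 (1 mol %), slow addition of 11 (1.5 equiv), hexanes, −20 °C → rt; then toluene, 110 °C
Reagents that add atoms: none
Why: Rh(II) decomposition of 11 gives a donor/acceptor carbenoid that cyclopropanates the terminal vinyl group of 8 to the cis-divinylcyclopropane 12, which on heating undergoes a boat [3,3]-sigmatropic (Cope) shift that breaks the C4–C6 cyclopropane bond and makes the C8–C8a bond. The closest known reaction type is the tandem cyclopropanation/Cope formal [4+3] cycloaddition of 2-siloxyvinyl diazoacetates with 1,3-dienes, including 2-substituted 1-vinylcycloalkenes that form a quaternary carbon. The transient three-membered ring closes by (2+1) carbene transfer and the seven-membered ring closes by the ring-enlarging [3,3] shift, overall a 4+3 union of C5–C4–C3a–C8a with C6–C7–C8. The new quaternary stereocentre C8a (R) follows through the boat transition state from the (1R,2S) configuration of the cyclopropane, which the chiral catalyst sets by choosing the face of the vinyl group; in addition, only this cyclopropane diastereomer can rearrange with the forming bridge anti to the C3 dioxolanyl group. The step needs chemoselectivity for the vinyl group (secured by the steric shielding of the tetrasubstituted ring olefin), the cis cyclopropane geometry (inherent to donor/acceptor carbenoids) and facial control (catalyst antipode), while the hindered Cope terminus with the inward methyl group is overcome thermally.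

Step 9
Reactants: 13 methyl (3S,8aR)-7-[(tert-butyldimethylsilyl)oxy]-8a-methyl-3-(2-methyl-1,3-dioxolan-2-yl)-1,2,3,5,8,8a-hexahydroazulene-6-carboxylate
Product: 14 methyl (3S,3aS,8aR)-7-[(tert-butyldimethylsilyl)oxy]-8a-methyl-3-(2-methyl-1,3-dioxolan-2-yl)-1,2,3,3a,4,5,8,8a-octahydroazulene-6-carboxylate
Conditions: H2 (5 bar), 5 % Pt/C, EtOAc, rt
Reagents that add atoms: none
Why: Heterogeneous catalytic hydrogenation should reduce only the trisubstituted C3a=C4 bond (the tetrasubstituted push–pull β-siloxy acrylate is inert), with syn delivery of H2 from the face opposite both the C8a methyl and the C3 dioxolanyl group, which sets C3a (S) and the trans ring fusion.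

Step 10
Reactants: 14 methyl (3S,3aS,8aR)-7-[(tert-butyldimethylsilyl)oxy]-8a-methyl-3-(2-methyl-1,3-dioxolan-2-yl)-1,2,3,3a,4,5,8,8a-octahydroazulene-6-carboxylate
Product: 15 [(3S,3aS,8aR)-7-[(tert-butyldimethylsilyl)oxy]-8a-methyl-3-(2-methyl-1,3-dioxolan-2-yl)-1,2,3,3a,4,5,8,8a-octahydroazulen-6-yl]methanol
Conditions: DIBAL-H (2.5 equiv), CH2Cl2, −78 → −40 °C; Rochelle salt
Reagents that add atoms: none
Why: DIBAL-H 1,2-reduction of the vinylogous carbonate ester should give the allylic alcohol without affecting a stereocentre.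

Step 11
Reactants: 15 [(3S,3aS,8aR)-7-[(tert-butyldimethylsilyl)oxy]-8a-methyl-3-(2-methyl-1,3-dioxolan-2-yl)-1,2,3,3a,4,5,8,8a-octahydroazulen-6-yl]methanol
Product: 16 (3S,3aS,8aR)-8a-methyl-6-methylidene-3-(2-methyl-1,3-dioxolan-2-yl)decahydroazulen-7-one
Conditions: CSA (5 mol %), CH2Cl2, 0 °C; used at once
Reagents that add atoms: none
Why: Acid-induced ionisation of the allylic alcohol assisted by the silyl enol ether (the unveiling step of a Stork–Danheiser-type transposition) expels the silanol and gives the α-methylene ketone, and the anhydrous catalytic acid should leave the dioxolane intact.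

Step 12
Reactants: 16 (3S,3aS,8aR)-8a-methyl-6-methylidene-3-(2-methyl-1,3-dioxolan-2-yl)decahydroazulen-7-one
Product: 17 (3S,3aS,7R,8aR)-8a-methyl-6-methylidene-3-(2-methyl-1,3-dioxolan-2-yl)decahydroazulen-7-ol
Conditions: DIBAL-H (1.2 equiv), CH2Cl2, −78 °C
Reagents that add atoms: none
Why: 1,2-Reduction of the enone by the bulky aluminium hydride should occur on the carbonyl face anti to the pseudo-axial C8a methyl group (1,3 to the carbonyl), giving the 7R alcohol (OH cis to the methyl) that the later inversion requires.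

Step 13
Reactants: 17 (3S,3aS,7R,8aR)-8a-methyl-6-methylidene-3-(2-methyl-1,3-dioxolan-2-yl)decahydroazulen-7-ol
Product: 18 1-[(3S,3aS,7R,8aR)-7-hydroxy-8a-methyl-6-methylidenedecahydroazulen-3-yl]ethan-1-one
Conditions: PPTS (0.3 equiv), THF/H2O (4:1), 50 °C
Reagents that add atoms: water, O
Why: Mild acid-catalysed ketal hydrolysis unmasks the methyl ketone only now, when C3a is sp3 and no conjugation pathway threatens C3, under conditions chosen not to enolise the ketone.

Step 14
Reactants: 18 1-[(3S,3aS,7R,8aR)-7-hydroxy-8a-methyl-6-methylidenedecahydroazulen-3-yl]ethan-1-one; 19 allylmagnesium bromide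
Product: 20 (3S,3aS,7R,8aR)-3-[(2S)-2-hydroxypent-4-en-2-yl]-8a-methyl-6-methylidenedecahydroazulen-7-ol
Conditions: 19 (3 equiv), THF, −78 °C; aq. NH4Cl
Reagents that add atoms: none
Why: Grignard addition under Felkin–Anh control, with the ring-fusion carbon C3a as the large α-substituent anti to the nucleophile and C2H2 on the carbonyl-oxygen side, should give the (S)-configured tertiary carbinol.

Step 15
Reactants: 20 (3S,3aS,7R,8aR)-3-[(2S)-2-hydroxypent-4-en-2-yl]-8a-methyl-6-methylidenedecahydroazulen-7-ol
Product: 21 (3S,3aS,7S,8aR)-3-[(2S)-2-hydroxypent-4-en-2-yl]-8a-methyl-6-methylidenedecahydroazulen-7-yl acetate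
Conditions: PPh3, DIAD, AcOH, toluene, 0 °C → rt
Reagents that add atoms: acetic acid, CC(=O)O
Why: Mitsunobu esterification, in which acetate displaces the activated secondary allylic alcohol by SN2 from the open face anti to the angular methyl, inverts C7 to S while the tertiary alcohol does not react.

Step 16
Reactants: 21 (3S,3aS,7S,8aR)-3-[(2S)-2-hydroxypent-4-en-2-yl]-8a-methyl-6-methylidenedecahydroazulen-7-yl acetate; 22 2-methylbut-3-en-2-ol
Product: 23 (3S,3aS,7S,8aR)-3-[(2S,4E)-2,6-dihydroxy-6-methylhept-4-en-2-yl]-8a-methyl-6-methylidenedecahydroazulen-7-yl acetate (CNP0290154.1)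
Conditions: Hoveyda–Grubbs II (5 mol %), 22 (6 equiv), CH2Cl2, 40 °C
Reagents that add atoms: none
Why: Olefin cross-metathesis of the terminal allyl group with the slowly homodimerising tertiary allylic alcohol should give the E-disubstituted alkene, with the 1,1-disubstituted exocyclic methylene and the allylic acetate as spectators.

**Compound list**

1 | (S)-(−)-limonene, (4S)-1-methyl-4-(prop-1-en-2-yl)cyclohex-1-ene | CC1=CC[C@H](CC1)C(C)=C | starting material
2 | limonene-8,9-diol, 2-[(1S)-4-methylcyclohex-3-en-1-yl]propane-1,2-diol (both epimers at the carbinol carbon) | CC1=CC[C@H](CC1)C(C)(O)CO | intermediate (not isolated)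
3 | 1-[(1S)-4-methylcyclohex-3-en-1-yl]ethan-1-one | CC1=CC[C@H](CC1)C(C)=O | intermediate
4 | 2-methyl-2-[(1S)-4-methylcyclohex-3-en-1-yl]-1,3-dioxolane | CC1=CC[C@H](CC1)C2(C)OCCO2 | intermediate
5 | secondary ozonide of 4, (4S)-1-methyl-4-(2-methyl-1,3-dioxolan-2-yl)-7,8,9-trioxabicyclo[4.2.1]nonane (diastereomers at the two acetal carbons) | CC12OOC(O1)C[C@H](CC2)C3(C)OCCO3 | intermediate (not isolated)
6 | (3S)-3-(2-methyl-1,3-dioxolan-2-yl)-6-oxoheptanal | O=CC[C@H](CCC(C)=O)C1(C)OCCO1 | intermediate
7 | (5S)-2-methyl-5-(2-methyl-1,3-dioxolan-2-yl)cyclopent-1-ene-1-carbaldehyde | O=CC1=C(C)CC[C@@H]1C2(C)OCCO2 | intermediate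
8 | 2-[(1S)-2-ethenyl-3-methylcyclopent-2-en-1-yl]-2-methyl-1,3-dioxolane | C=CC1=C(C)CC[C@@H]1C2(C)OCCO2 | intermediate
9 | methyl acetoacetate | CC(=O)CC(=O)OC | starting material
10 | methyl 2-diazo-3-oxobutanoate | CC(=O)C(=[N+]=[N-])C(=O)OC | intermediate
11 | methyl 3-[(tert-butyldimethylsilyl)oxy]-2-diazobut-3-enoate | C=C(O[Si](C)(C)C(C)(C)C)C(=[N+]=[N-])C(=O)OC | intermediate
12 | methyl (1R,2S)-1-{1-[(tert-butyldimethylsilyl)oxy]ethenyl}-2-[(5S)-2-methyl-5-(2-methyl-1,3-dioxolan-2-yl)cyclopent-1-en-1-yl]cyclopropane-1-carboxylate (cis-divinylcyclopropane) | COC(=O)[C@]1(C(O[Si](C)(C)C(C)(C)C)=C)C[C@H]1C2=C(C)CC[C@@H]2C3(C)OCCO3 | intermediate (not isolated)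
13 | methyl (3S,8aR)-7-[(tert-butyldimethylsilyl)oxy]-8a-methyl-3-(2-methyl-1,3-dioxolan-2-yl)-1,2,3,5,8,8a-hexahydroazulene-6-carboxylate | COC(=O)C1=C(O[Si](C)(C)C(C)(C)C)C[C@@]2(C)CC[C@H](C3(C)OCCO3)C2=CC1 | intermediate
14 | methyl (3S,3aS,8aR)-7-[(tert-butyldimethylsilyl)oxy]-8a-methyl-3-(2-methyl-1,3-dioxolan-2-yl)-1,2,3,3a,4,5,8,8a-octahydroazulene-6-carboxylate (trans-fused) | COC(=O)C1=C(O[Si](C)(C)C(C)(C)C)C[C@@]2(C)CC[C@H](C3(C)OCCO3)[C@@H]2CC1 | intermediate
15 | [(3S,3aS,8aR)-7-[(tert-butyldimethylsilyl)oxy]-8a-methyl-3-(2-methyl-1,3-dioxolan-2-yl)-1,2,3,3a,4,5,8,8a-octahydroazulen-6-yl]methanol | OCC1=C(O[Si](C)(C)C(C)(C)C)C[C@@]2(C)CC[C@H](C3(C)OCCO3)[C@@H]2CC1 | intermediate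
16 | (3S,3aS,8aR)-8a-methyl-6-methylidene-3-(2-methyl-1,3-dioxolan-2-yl)decahydroazulen-7-one | C=C1CC[C@H]2[C@@H](C3(C)OCCO3)CC[C@]2(C)CC1=O | intermediate
17 | (3S,3aS,7R,8aR)-8a-methyl-6-methylidene-3-(2-methyl-1,3-dioxolan-2-yl)decahydroazulen-7-ol (7-OH cis to the 8a-methyl) | C=C1CC[C@H]2[C@@H](C3(C)OCCO3)CC[C@]2(C)C[C@H]1O | intermediate
18 | 1-[(3S,3aS,7R,8aR)-7-hydroxy-8a-methyl-6-methylidenedecahydroazulen-3-yl]ethan-1-one | C=C1CC[C@H]2[C@@H](C(C)=O)CC[C@]2(C)C[C@H]1O | intermediate
19 | allylmagnesium bromide | C=CC[Mg]Br | starting material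
20 | (3S,3aS,7R,8aR)-3-[(2S)-2-hydroxypent-4-en-2-yl]-8a-methyl-6-methylidenedecahydroazulen-7-ol | C=C1CC[C@H]2[C@@H]([C@@](C)(O)CC=C)CC[C@]2(C)C[C@H]1O | intermediate
21 | (3S,3aS,7S,8aR)-3-[(2S)-2-hydroxypent-4-en-2-yl]-8a-methyl-6-methylidenedecahydroazulen-7-yl acetate | C=C1CC[C@H]2[C@@H]([C@@](C)(O)CC=C)CC[C@]2(C)C[C@@H]1OC(C)=O | intermediate
22 | 2-methylbut-3-en-2-ol | C=CC(C)(C)O | starting material
23 | (3S,3aS,7S,8aR)-3-[(2S,4E)-2,6-dihydroxy-6-methylhept-4-en-2-yl]-8a-methyl-6-methylidenedecahydroazulen-7-yl acetate (CNP0290154.1) | C=C1CC[C@H]2[C@@H]([C@@](C)(O)C/C=C/C(C)(C)O)CC[C@]2(C)C[C@@H]1OC(C)=O | target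

**Step count and risks**

Total step count: 16. Longest linear sequence: 14 steps (steps 1–5 and 8–16, from (S)-limonene); steps 6–7 make the diazo partner.

Steps most likely to fail:

Step 8. The carbenoid may be delivered to the wrong face of the vinyl group when the catalyst preference and the bias of the resident C3 stereocentre oppose each other (poor diastereofacial selectivity), and the boat Cope shift may stall at the fully substituted terminus, so that the cyclopropane decomposes or isomerises instead of rearranging. The fallback sets out from 7 and comes back at 16, and replaces the cycloaddition by a sigmatropic/organochromium ring construction. 1,2-Reduction of the enal (NaBH4, CeCl3, MeOH) should give the allylic alcohol F1. A Johnson–Claisen rearrangement (CH3C(OEt)3, cat. EtCO2H, 140 °C) should place the two-carbon ester unit on C8a from the face anti to the dioxolanyl group and leave an exocyclic methylene on C3a, giving the ester F2. 9-BBN should add from the face opposite the methyl and dioxolanyl groups (setting C3a) to give the alkylborane F3, which is coupled in the same flask with 2,3-dibromopropene (CuI cat., KOt-Bu) to the 2-bromoalkene F4. DIBAL-H at −78 °C should give the aldehyde F5. Nozaki–Hiyama–Kishi cyclisation (CrCl2, cat. NiCl2, DMF, high dilution) closes the seven-membered ring between C6 and C7 to a mixture of 17 and its C7 epimer F6, and Dess–Martin oxidation of the mixture converges on 16.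

Step 15. The activated allylic alcohol may react by SN2′ substitution or elimination instead of clean inversion, and the outcome also depends on the hydride of step 12 having attacked anti to the angular methyl group. The fallback sets out from 20 and comes back at 21, and replaces inversion by reagent control. Dess–Martin periodinane (NaHCO3, CH2Cl2) should oxidise only the secondary allylic alcohol to the enone F7. Corey–Bakshi–Shibata reduction with the (R)-oxazaborolidine and catecholborane at −78 °C (the antipode expected by the usual model to deliver hydride syn to the angular methyl) should give the 7S alcohol F8. Ac2O, pyridine and cat. DMAP at 0 °C then acetylate the secondary alcohol selectively to 21.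

Step 9. Hydrogen may be delivered to the wrong face, or the C3a=C4 bond may migrate on the metal surface before it is reduced (loss of the ring-fusion stereochemistry). The fallback sets out from 13 and comes back at 14: a radical hydrogen-atom-transfer hydrogenation (Mn(dpm)3, PhSiH3, t-BuOOH, i-PrOH, rt), which reduces hindered trisubstituted olefins through a tertiary radical and favours the trans ring fusion. It makes no compound outside the list (F0).

Further compounds
F1 | step 8 | [(5S)-2-methyl-5-(2-methyl-1,3-dioxolan-2-yl)cyclopent-1-en-1-yl]methanol | OCC1=C(C)CC[C@@H]1C2(C)OCCO2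
F2 | step 8 | ethyl 2-[(1R,3S)-1-methyl-2-methylidene-3-(2-methyl-1,3-dioxolan-2-yl)cyclopentyl]acetate | CCOC(=O)C[C@@]1(C)CC[C@H](C2(C)OCCO2)C1=C
F3 | step 8 | ethyl 2-[(1R,2S,3S)-2-[(9-borabicyclo[3.3.1]nonan-9-yl)methyl]-1-methyl-3-(2-methyl-1,3-dioxolan-2-yl)cyclopentyl]acetate | CCOC(=O)C[C@@]1(C)CC[C@H](C2(C)OCCO2)[C@@H]1CB3C4CCCC3CCC4
F4 | step 8 | ethyl 2-[(1R,2S,3S)-2-(3-bromobut-3-en-1-yl)-1-methyl-3-(2-methyl-1,3-dioxolan-2-yl)cyclopentyl]acetate | CCOC(=O)C[C@@]1(C)CC[C@H](C2(C)OCCO2)[C@@H]1CCC(Br)=C
F5 | step 8 | 2-[(1R,2S,3S)-2-(3-bromobut-3-en-1-yl)-1-methyl-3-(2-methyl-1,3-dioxolan-2-yl)cyclopentyl]acetaldehyde | O=CC[C@@]1(C)CC[C@H](C2(C)OCCO2)[C@@H]1CCC(Br)=C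
F6 | step 8 | (3S,3aS,7S,8aR)-8a-methyl-6-methylidene-3-(2-methyl-1,3-dioxolan-2-yl)decahydroazulen-7-ol | C=C1CC[C@H]2[C@@H](C3(C)OCCO3)CC[C@]2(C)C[C@@H]1O
F7 | step 15 | (3S,3aS,8aR)-3-[(2S)-2-hydroxypent-4-en-2-yl]-8a-methyl-6-methylidenedecahydroazulen-7-one | C=C1CC[C@H]2[C@@H]([C@@](C)(O)CC=C)CC[C@]2(C)CC1=O
F8 | step 15 | (3S,3aS,7S,8aR)-3-[(2S)-2-hydroxypent-4-en-2-yl]-8a-methyl-6-methylidenedecahydroazulen-7-ol | C=C1CC[C@H]2[C@@H]([C@@](C)(O)CC=C)CC[C@]2(C)C[C@@H]1O
F0 | step 9 | none | none
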